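**Retrosynthetic overview**
1. Feature: the two carbonyl oxygens stand para on C1 and C4 of the only ring, with the C19 chain on C2. C1 and C4 are therefore the termini of a cyclohexa-1,3-diene that carries the chain on its inner carbon C2.
2. Quinone ⇒ hydroquinone ⇒ 2-nonadecylcyclohex-2-ene-1,4-dione ⇒ γ-hydroxyenones ⇒ 2,3-dioxabicyclo[2.2.2]oct-5-ene endoperoxide. This stretch needs only O–O cleavage, tautomerisation and two oxidations.
3. Endoperoxide ⇒ 2-nonadecylcyclohexa-1,3-diene + singlet O2. One [4+2] cycloaddition makes the C1–O and C4–O bonds together.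
4. Diene ⇒ cyclohexa-1,5-dien-1-yl triflate (kinetic enolate of cyclohexenone) + B-nonadecyl-9-BBN (from nonadec-1-ene), joined by a B-alkyl Suzuki–Miyaura C(sp2)–C(sp3) coupling.
5. Ring order: the carbocycle is bought. The 1,2-dioxine bridge ring is the only ring formed (key step) and it is opened again one step later.

Key step: step 3

Remark: the target is achiral. Compounds 10, 11 and 12 are racemates with one enantiomer drawn, and their stereocentres are erased by the end of step 5.

**Step 1**
Reactants: 1 cyclohex-2-en-1-one; 2 N-phenylbis(trifluoromethanesulfonimide)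
Product: 4 cyclohexa-1,5-dien-1-yl trifluoromethanesulfonate, via lithium cyclohexa-1,5-dien-1-olate 3 (not isolated)
Conditions: LiN(i-Pr)2 (1.1 equiv), THF, −78 °C, slow addition of 1; then 2 (1.05 equiv), −78 °C → rt; H2O quench
Reagents that add atoms: N-phenylbis(trifluoromethanesulfonimide), O=S(=O)(N(c1ccccc1)S(=O)(=O)C(F)(F)F)C(F)(F)F
Why: Irreversible kinetic deprotonation at −78 °C removes the α′ proton at C6 rather than the γ proton, and O-sulfonylation of the cross-conjugated lithium dienolate (enol triflate formation) places the leaving group on the inner diene carbon.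

**Step 2**
Reactants: 5 nonadec-1-ene; 6 9-borabicyclo[3.3.1]nonane (9-BBN); 4 cyclohexa-1,5-dien-1-yl trifluoromethanesulfonate
Product: 8 2-nonadecylcyclohexa-1,3-diene, via 9-nonadecyl-9-borabicyclo[3.3.1]nonane 7 (not isolated)
Conditions: 5 + 6 (0.5 M in THF), 0 °C → rt; then 3 M aq K3PO4, 4, PdCl2(dppf)·CH2Cl2 (5 mol %), THF–DMF, 50 °C, Ar (degassed)
Reagents that add atoms: none
Why: Anti-Markovnikov hydroboration puts boron on the terminal carbon, and the B-alkyl Suzuki–Miyaura coupling of the base-activated borane with the alkenyl triflate leaves the diene in place because the wide-bite-angle dppf ligand makes reductive elimination faster than β-hydride elimination.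

**Step 3**
Reactants: 8 2-nonadecylcyclohexa-1,3-diene; 9 dioxygen
Product: 10 (1RS,4SR)-5-nonadecyl-2,3-dioxabicyclo[2.2.2]oct-5-ene (racemic, (1S,4R) drawn)
Conditions: O2 (1 atm, bubbling), tetraphenylporphyrin (0.5 mol %), CH2Cl2, 0 °C, white LED (λ > 400 nm); concentrate below 25 °C
Reagents that add atoms: dioxygen, O=O
Why: Energy transfer from photoexcited tetraphenylporphyrin to ground-state O2 gives singlet oxygen, an electrophilic two-atom dienophile that adds to the diene termini C1 and C4 of 8 in a concerted suprafacial [π4s+π2s] cycloaddition, the reaction type known from the photooxygenation of α-terpinene and of α-phellandrene, the latter having the same 2-alkylcyclohexa-1,3-diene pattern. The one new ring, the six-membered 3,6-dihydro-1,2-dioxine C1–O–O–C4–C3=C2, is closed by intermolecular cycloaddition with both C–O bonds made in the same event, which turns the carbocycle into the 2,3-dioxabicyclo[2.2.2]oct-5-ene. The two new bridgehead stereocentres are tied to each other by delivery of the O–O unit to a single face of the flat diene (a two-atom bridge cannot span opposite faces), and since the faces of achiral 8 are enantiotopic, 10 should form as a racemate whose stereocentres are removed in steps 4 and 5. No regiochemical question arises because O2 is symmetrical and the chain position next to one oxygenated carbon is already fixed in 8. The selectivity needed is chemoselectivity for [4+2] over the ene mode at the ring C6 methylene and the first chain methylene and over dehydrogenation to the arene; the ring-locked s-cis geometry with its short C1–C4 distance and the donor alkyl group on C2, which raises the diene HOMO, secure it, supported by low temperature, an aprotic solvent with a long singlet-oxygen lifetime and stopping the irradiation at full conversion.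

**Step 4**
Reactants: 10 (1RS,4SR)-5-nonadecyl-2,3-dioxabicyclo[2.2.2]oct-5-ene
Product: 11 rac-4-hydroxy-3-nonadecylcyclohex-2-en-1-one and 12 rac-4-hydroxy-2-nonadecylcyclohex-2-en-1-one (regioisomers carried on together)
Conditions: Et3N (0.5 equiv), CH2Cl2, 0 °C → rt
Reagents that add atoms: none
Why: In the Kornblum–DeLaMare rearrangement Et3N removes a bridgehead hydrogen lying antiperiplanar to the weak O–O bond, so an E2-like fragmentation gives a ketone at that carbon and a hydroxyl at the other bridgehead with its configuration carried over from 10; attack at the less hindered bridgehead remote from the chain should favour 11, and both isomers serve the next step.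

**Step 5**
Reactants: 11 rac-4-hydroxy-3-nonadecylcyclohex-2-en-1-one; 12 rac-4-hydroxy-2-nonadecylcyclohex-2-en-1-one
Product: 13 2-nonadecylcyclohex-2-ene-1,4-dione
Conditions: Dess–Martin periodinane (1.3 equiv), CH2Cl2, 0 °C → rt; aq Na2S2O3/NaHCO3 wash; used crude
Reagents that add atoms: none
Why: The Dess–Martin oxidation converts the secondary allylic alcohol of either regioisomer under mild conditions by ligand exchange at pentavalent iodine, so both isomers converge on one enedione and the last stereocentre disappears.

**Step 6**
Reactants: 13 2-nonadecylcyclohex-2-ene-1,4-dione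
Product: 15 2-nonadecyl-1,4-benzoquinone (target), via 2-nonadecylbenzene-1,4-diol 14 (not isolated)
Conditions: p-TsOH·H2O (10 mol %), THF, rt, Ar; then Ag2O (2 equiv), rt, dark; filtration through Celite
Reagents that add atoms: none
Why: Acid-catalysed double keto–enol tautomerisation is driven by the gain of aromaticity, and Ag2O then removes two electrons and two protons in the classical hydroquinone-to-quinone oxidation without touching the saturated chain.

**Compound list**
1 | cyclohex-2-en-1-one | O=C1C=CCCC1 | starting material
2 | N-phenylbis(trifluoromethanesulfonimide) | O=S(=O)(N(c1ccccc1)S(=O)(=O)C(F)(F)F)C(F)(F)F | starting material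
3 | lithium cyclohexa-1,5-dien-1-olate | [Li+].[O-]C1=CCCC=C1 | intermediate
4 | cyclohexa-1,5-dien-1-yl trifluoromethanesulfonate | O=S(=O)(OC1=CCCC=C1)C(F)(F)F | intermediate
5 | nonadec-1-ene | CCCCCCCCCCCCCCCCCC=C | starting material
6 | 9-borabicyclo[3.3.1]nonane | C1CC2CCCC(C1)B2 | starting material
7 | 9-nonadecyl-9-borabicyclo[3.3.1]nonane | CCCCCCCCCCCCCCCCCCCB1C2CCCC1CCC2 | intermediate
8 | 2-nonadecylcyclohexa-1,3-diene | CCCCCCCCCCCCCCCCCCCC1=CCCC=C1 | intermediate
9 | dioxygen | O=O | starting material
10 | (1RS,4SR)-5-nonadecyl-2,3-dioxabicyclo[2.2.2]oct-5-ene, (1S,4R) drawn | CCCCCCCCCCCCCCCCCCCC1=C[C@@H]2CC[C@H]1OO2 | intermediate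
11 | rac-4-hydroxy-3-nonadecylcyclohex-2-en-1-one, (4R) drawn | CCCCCCCCCCCCCCCCCCCC1=CC(=O)CC[C@H]1O | intermediate
12 | rac-4-hydroxy-2-nonadecylcyclohex-2-en-1-one, (4S) drawn | CCCCCCCCCCCCCCCCCCCC1=C[C@@H](O)CCC1=O | intermediate
13 | 2-nonadecylcyclohex-2-ene-1,4-dione | CCCCCCCCCCCCCCCCCCCC1=CC(=O)CCC1=O | intermediate
14 | 2-nonadecylbenzene-1,4-diol | CCCCCCCCCCCCCCCCCCCc1cc(O)ccc1O | intermediate
15 | 2-nonadecylcyclohexa-2,5-diene-1,4-dione (2-nonadecyl-1,4-benzoquinone) | CCCCCCCCCCCCCCCCCCCC1=CC(=O)C=CC1=O | target

**Step count**
Total: 6 steps. Hydroboration and coupling share one flask, as do tautomerisation and final oxidation.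
Longest linear sequence: 6 steps (1 → 4 → 8 → 10 → 11/12 → 13 → 15).

**Steps most likely to fail**

Step 3. Possible failures:
- Hydrogen abstraction in the ene mode at the allylic methylenes.
- Oxidative aromatisation of the diene.
- A second oxygenation of the product alkene.
- Sensitised rearrangement of the peroxide on prolonged irradiation.

The fallback sets out from 8 and installs the two oxygens with palladium instead of light. A palladium-catalysed 1,4-diacetoxylation of the diene (Pd(OAc)2, LiOAc, catalytic p-benzoquinone, MnO2, AcOH–pentane, rt) should give rac-trans-2-nonadecylcyclohex-2-ene-1,4-diyl diacetate F1. Methanolysis (K2CO3, MeOH–THF) should give rac-trans-2-nonadecylcyclohex-2-ene-1,4-diol F2. Oxidation of both carbinols with Dess–Martin periodinane (2.5 equiv) returns to the route at 13.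

Step 2. Possible failures:
- Slow transmetalation of the alkylborane, leaving time for hydrolysis of the triflate by the aqueous base.
- β-Hydride elimination.
- Migration of the diene double bonds, or aromatisation, induced by palladium hydride.

The fallback sets out from 1 and uses borane 7, so it also bypasses step 1.
- α-Iodination of 1 (I2, pyridine–CH2Cl2, 0 °C → rt) gives 2-iodocyclohex-2-en-1-one F3.
- B-alkyl Suzuki–Miyaura coupling with 7 (PdCl2(dppf), AsPh3, Cs2CO3, DMF–THF–H2O, rt) gives 2-nonadecylcyclohex-2-en-1-one F4.
- Condensation with p-toluenesulfonohydrazide (EtOH, warm) gives the (E)-tosylhydrazone of 2-nonadecylcyclohex-2-en-1-one F5. Its sulfonamide nitrogen lies syn to the α′ methylene.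
- A Shapiro reaction (MeLi, 2.5 equiv, Et2O, 0 °C → rt, then H2O) then creates the second ring double bond regiospecifically and returns to the route at 8.

Step 4. Possible failures:
- Base-induced further isomerisation of the γ-hydroxyenones through their dienols to the saturated dione level.
- Sluggish bridgehead deprotonation that lets thermal O–O homolysis compete.

The fallback sets out from 10 and cleaves the peroxide reductively instead of by base. Thiourea (MeOH–CH2Cl2, rt) should give rac-cis-2-nonadecylcyclohex-2-ene-1,4-diol F6, with both hydroxyls on the face set in the cycloaddition. Double Dess–Martin oxidation (2.5 equiv, CH2Cl2) returns to the route at 13.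

**Further compounds**
F1 | step 3 | rac-trans-2-nonadecylcyclohex-2-ene-1,4-diyl diacetate, (1R,4R) drawn | CCCCCCCCCCCCCCCCCCCC1=C[C@H](OC(C)=O)CC[C@H]1OC(C)=O
F2 | step 3 | rac-trans-2-nonadecylcyclohex-2-ene-1,4-diol, (1R,4R) drawn | CCCCCCCCCCCCCCCCCCCC1=C[C@H](O)CC[C@H]1O
F3 | step 2 | 2-iodocyclohex-2-en-1-one | O=C1CCCC=C1I
F4 | step 2 | 2-nonadecylcyclohex-2-en-1-one | CCCCCCCCCCCCCCCCCCCC1=CCCCC1=O
F5 | step 2 | N'-[(1E)-2-nonadecylcyclohex-2-en-1-ylidene]-4-methylbenzenesulfonohydrazide | Cc1ccc(cc1)S(=O)(=O)N/N=C1/C(CCCCCCCCCCCCCCCCCCC)=CCCC1
F6 | step 4 | rac-cis-2-nonadecylcyclohex-2-ene-1,4-diol, (1R,4S) drawn | CCCCCCCCCCCCCCCCCCCC1=C[C@@H](O)CC[C@H]1O
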